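If the eta flask has stopped while 84.8 % of its starting material is still there, a remedy has to shift a balance, not raise a speed.

| flask | starting material | coupling partner | free catalyst | temperature | remark | time |
|---|---|---|---|---|---|---|
| eta | 0.64 M | 1.3 equiv | 0.2 mol% | 35 °C | the very flask that is asked about, followed so far |  |
| gamma | 0.64 M | 1.3 equiv | 0.2 mol% | 41 °C | run made earlier |  |
| flask | 0.64 M | 1.30 equiv | 0.2 mol% | 35 °C |  | 25 h |

| run | time / min | target / % | starting material / % |
|---|---|---|---|
| eta | 120 | 7.8 | 88.7 |
| eta | 240 | 9.5 | 85.8 |
| eta | 480 | 11.1 | 85.7 |
| eta | 720 | 10.5 | 84.8 |
| eta | 1500 | 11.0 | 84.8 |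
| gamma | 120 | 5.6 | 91.7 |
| gamma | 240 | 6.9 | 90.5 |
| gamma | 480 | 6.3 | 91.2 |
| gamma | 720 | 6.2 | 91.6 |
| gamma | 1500 | 6.5 | 90.3 |

(readings scatter by 0.5 percentage points)

- elm: at 25 h add free catalyst, 100 % of the amount charged, then wait 25 h
- maple: at 25 h raise the temperature by 20 K, then wait 25 h
- larch: at 25 h take out 90 % of the target then present, then wait 25 h
- cedar: change nothing and wait 25 h more

* target, in percent of the starting material first charged, at 25 h
* the remedy with the largest gain of target, or "none" below 2 percentage points (elm / maple / larch / cedar / none)
* target present, with what was taken out counted in, in percent of the starting material first charged, after elm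
* target present, with what was taken out counted in, in percent of the starting material first charged, after maple

- target that was removed still counts
- steps that have been proposed: starting material + free catalyst <-> catalyst intermediate A; coupling partner + catalyst intermediate A <-> catalyst intermediate B; catalyst intermediate B <-> free catalyst + target; target + free catalyst <-> isomer of the product + free catalyst
- additions bring no volume worth counting

Eta reads 11.1 %, 10.5 % and 11.0 % of target from 480 min on, flat within the scatter, so the reckoning here for the flask at 25 h, which is eta itself, is their mean, 10.9 %.

But the balance of eta's last reading lacks 4.20 %, presumably isomer of the product. The proposed steps add up to starting material + coupling partner <-> target, with free catalyst returned. So at rest the forward rate of that sum can be divided by the back rate, and time drops out (thermodynamic control).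

In eta, with coupling partner taken to have lost what starting material lost, the last reading gives 0.177 /M for Q, the concentration of target over that of starting material times that of coupling partner.

Gamma, the hotter run, gives the lower 0.0935 /M, so maple should lose target. Free catalyst does not appear in Q, so elm should gain nothing.

Larch takes out 9.90 % of the charge. As a first pass, the reacted share is taken to grow by that amount to 25.1 %, and Q then allows 8.88 % of target in the flask. The gain, with what was removed counted in, is about 7.9 percentage points, so this reckoning chooses larch.

The forecast reads the plateau as “an exothermic equilibrium ceiling, not catalyst death”: 11 % now, larch as the remedy, 11 % after elm, 2 % after maple.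

The flask gives 10.9 %, larch with a gain of 8.2 points, 10.9 % after elm and 1.50 % after maple, so the forecast held.

    starting material + free catalyst ⇌ catalyst intermediate A (K = 0.946 /M, k = 1.02 /M/s, Ea = 49.0 kJ/mol, ΔH = −8.00 kJ/mol)
    coupling partner + catalyst intermediate A ⇌ catalyst intermediate B (K = 0.447 /M, k = 32.1 /M/s, Ea = 48.0 kJ/mol, ΔH = −30.0 kJ/mol)
    catalyst intermediate B ⇌ free catalyst + target (K = 0.410 M, k = 0.115 /s, Ea = 75.0 kJ/mol, ΔH = −55.0 kJ/mol)
    target + free catalyst ⇌ isomer of the product + free catalyst, rate k4*[free catalyst]*[target] forward; the back reaction follows from the equilibrium constant (K = 0.357, k = 1.21 /M/s, Ea = 62.0 kJ/mol, ΔH = 37.0 kJ/mol)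
    (constants at 35 °C)

The flask has come to rest: its simulated amounts at 1500 min give Q = 0.173 /M, beside 0.177 /M from eta. Ten times the time leaves target where it stood: at 15000 min target is 10.9 %, isomer of the product 3.89 % and starting material 85.1 %, and cedar adds 0 points. A neighbour flask with 0.26 M of starting material ends with 93.0 % of it and 95 % of its coupling partner, from which 0.177 /M gives 5.25 % of target; that neighbour flask holds 5.15 %.

The numbers in the tables were computed for substances that don't exist, and the scatter is random.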